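| setting | north-west | west | east | south-west | south-east |
|---|---|---|---|---|---|
| substrate | 0.500 M | 0.250 M | 1.50 M | 0.500 M | 0.500 M |
| reagent | 0.600 M | 0.350 M | 0.600 M | 0.900 M | 0.600 M |
| free catalyst | 0.00100 M | 0.00100 M | 0.00100 M | 0.00100 M | 0.00100 M |
| product |  |  |  |  | 0.400 M |
| time |  |  |  |  | 45 h |

**The amounts.** The south-east flask holds the substrate, reagent and free catalyst of the north-west run, plus product worth 80.0% of its substrate charge.

| run | time / h | [substrate] / M |
|---|---|---|
| north-west run | 1.8 | 0.467 |
| north-west run | 3.1 | 0.452 |
| north-west run | 5.3 | 0.420 |
| north-west run | 9.0 | 0.385 |
| north-west run | 15 | 0.332 |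
| north-west run | 26 | 0.282 |
| north-west run | 45 | 0.215 |
| west run | 1.8 | 0.243 |
| west run | 3.1 | 0.231 |
| west run | 5.3 | 0.225 |
| west run | 9.0 | 0.206 |
| west run | 15 | 0.183 |
| west run | 26 | 0.172 |
| west run | 45 | 0.143 |
| east run | 1.8 | 1.421 |
| east run | 3.1 | 1.371 |
| east run | 5.3 | 1.312 |
| east run | 9.0 | 1.222 |
| east run | 15 | 1.130 |
| east run | 26 | 1.027 |
| east run | 45 | 0.956 |
| south-west run | 1.8 | 0.452 |
| south-west run | 3.1 | 0.425 |
| south-west run | 5.3 | 0.387 |
| south-west run | 9.0 | 0.344 |
| south-west run | 15 | 0.290 |
| south-west run | 26 | 0.224 |
| south-west run | 45 | 0.152 |

(standard deviation of a reading: 0.004 M)

- order of the initial rate in [substrate], near the charge of the north-west run, the rate being that where two percent of its substrate are product (one fixed amount of product, the same in the runs compared)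
- order of the initial rate in [reagent], near the charge of the north-west run, the rate being that where two percent of its substrate are product
- the west run starts with 0.250 M less of substrate and of reagent than the north-west run, and with no product. Compared where both hold the same amount of substrate, once fifteen percent of what the west run was charged with has turned into product, is the west run faster, slower or alike (within a tenth)?
- substrate in the south-east run at 45 h, as a share of the substrate charged

- Overall: substrate + reagent -> product, with free catalyst as catalyst.
- Constant volume, constant temperature.
- The analysis sees a species whether free or bound.
- "The second partner" is reagent.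
- An order is taken over about fifteen percent of the charge, up and down.

**The clock.** Substrate and reagent are used one for one, so a single scale can be read from the substrate readings. Take the ratio of reagent to substrate, divide it by its starting value, take the natural log, and divide by the charged excess of reagent over substrate. This is the integrated second-order rate law. With rate equal to a fixed constant times substrate times reagent, it rises evenly with time. At 45 h the north-west run reads 2.00 M⁻¹, its second-order clock. The north-west clock does not run evenly: at 15 h, a third of the time, it already stands at 0.810 M⁻¹.

**What matters.** The south-east charges of substrate, reagent and free catalyst equal the north-west ones, so they add no error. One standard deviation in the north-west reading at 45 h moves the share of charge by 0.800%. At 45 h the south-west run reads 1.75 M⁻¹, the west run 1.94 M⁻¹ and the east run 2.13 M⁻¹. Put on the north-west charge, the south-west reading leaves 46.5% of the substrate and the east reading 41.2%, a gap of 5.3 percentage points, wider than that reading error.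

**The product.** The added product remains to be weighed. Measured against the north-west substrate charge, the west run has made 21.4% by 45 h and the east run 109%, more than the south-east flask is given. Yet the east clock reads highest. The east run differs from the north-west run in its substrate charge too, so this comparison is no proof about product.

**The reckoning.** This reckoning carries the north-west clock over unchanged, so the south-east flask is reckoned to keep 43.0% of its substrate at 45 h.

**The forecast.** The forecast gives orders of 0.9 and 1, the west run faster, and 47%, above the share reckoned here, and on the cause it says “I lean towards decay”.

**The flask.** The south-east flask keeps 43.9%, with orders of 0.90 and 0.99, and the west run faster.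

    free catalyst + substrate ⇌ catalyst-substrate complex (330.1 M⁻¹ h⁻¹, 229.0 h⁻¹)
    catalyst-substrate complex + reagent → product + free catalyst (39.24 M⁻¹ h⁻¹)
    substrate + reagent → product (0.03816 M⁻¹ h⁻¹)
    free catalyst + reagent → spent catalyst + reagent (0.4752 M⁻¹ h⁻¹)

At equal substrate the west run goes 1.4 times as fast as the north-west run. The south-east share corresponds to a clock of 1.93 M⁻¹ at 45 h, beside the 2.00 M⁻¹ read in the north-west run. The east run turns a quarter of its charge into product at 15.5 h, where its clock reads 0.770 M⁻¹, and the north-west clock read 0.810 M⁻¹ at 15 h.

(The data are calculated for substances that don't exist, noise included.)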